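The route rests on disconnecting the C1''–C2'' bond of the side chain. Because the benzylic C1'' sits on C8 of ring A, ortho to the C7 phenol, the C7–O/C8–C1'' unit can be unmasked as an ortho-quinone methide. A chiral enamine of 5-methylhex-5-enal adds to its CH2 terminus and the C7 oxygen closes onto the aldehyde carbon. One operation thus forms C1''–C2'', sets (R)-C2'' and builds a ring A pyrano-fused lactol whose carbinol carbon later becomes the isopropenyl carbon. The precursor is 5,7-dihydroxy-8-(tosylmethyl)chromone; its 5-OH is left free, since chelation to the C4 carbonyl keeps it inert. C2 is set afterwards by catalytic asymmetric arylation of the chromone.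

Key step: step 5

Remark: the (S)-biaryl bisphosphine of step 13 is assumed to deliver the aryl group to the Re face of C2 (giving 2S), by analogy with its sense toward 2-cyclohexenone; the mirror-image ligand would be used if the sense proved opposite.

Step 1
Reactants: 1 5,7-dihydroxychromone (5,7-dihydroxy-4H-chromen-4-one)
Product: 2 8-[(dimethylamino)methyl]-5,7-dihydroxy-4H-chromen-4-one
Conditions: CH2(NMe2)2 (1.05 equiv), 1,4-dioxane, 80 °C
Reagents that add atoms: bis(dimethylamino)methane, CN(C)CN(C)C
Why: Phenol Mannich reaction in which the aminal delivers an iminium ion ortho to the acidic 7-OH, expected at C8 rather than C6 when the 5-OH is chelated (to be confirmed by HMBC, with minor C6 and bis-adducts removed by crystallisation), while the 7-phenolate form protects the pyranone from amine attack at C2.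

Step 2
Reactants: 2 8-[(dimethylamino)methyl]-5,7-dihydroxy-4H-chromen-4-one; 3 sodium p-toluenesulfinate
Product: 4 5,7-dihydroxy-8-[(4-methylphenyl)sulfonylmethyl]-4H-chromen-4-one
Conditions: 3 (1.5 equiv), AcOH–H2O (4:1), 90 °C
Reagents that add atoms: none
Why: Amine–sulfinate exchange of a phenolic Mannich base, in which hot aqueous acetic acid turns the benzylic dimethylamino group, activated by the ortho and para oxygens of ring A, into a leaving group and the S-nucleophilic sulfinate takes its place at the benzylic carbon to give an acid-stable sulfone, the amine being held as its acetate so that the exchange is not reversed.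

Step 3
Reactants: 5 4-bromo-2-methylbut-1-ene
Product: 7 5-methylhex-5-en-1-ol, via Grignard reagent 6 (not isolated)
Conditions: Mg, THF, 25–40 °C; then CuI (5 mol %), ethylene oxide (2.5 M in THF), −30 to 0 °C; sat. aq NH4Cl
Reagents that add atoms: ethylene oxide, C1CO1
Why: Grignard formation followed by copper-catalysed epoxide opening is a standard two-carbon homologation to the primary alcohol and leaves the 1,1-disubstituted alkene untouched.

Step 4
Reactants: 7 5-methylhex-5-en-1-ol
Product: 8 5-methylhex-5-enal
Conditions: TEMPO (10 mol %), PhI(OAc)2 (1.1 equiv), CH2Cl2, 20 °C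
Reagents that add atoms: none
Why: Nitroxyl-catalysed alcohol oxidation should stop cleanly at the aldehyde under near-neutral conditions that spare the alkene, and the volatile product is used as a solution.

Step 5
Reactants: 4 5,7-dihydroxy-8-[(4-methylphenyl)sulfonylmethyl]-4H-chromen-4-one; 8 5-methylhex-5-enal
Product: 13 (9R)-5,8-dihydroxy-9-(3-methylbut-3-en-1-yl)-9,10-dihydro-4H,8H-pyrano[2,3-f]chromen-4-one (ring A pyrano-fused lactol; both C8 anomers; C9 is C2'' of the target), via o-quinone methide 9 (not isolated), via enamine 10 (not isolated), via iminium phenolate 11 (not isolated), via hydroxy aldehyde 12 (not isolated)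
Conditions: (S)-α,α-diphenylprolinol trimethylsilyl ether (20 mol %), 8 (3 equiv), Na2CO3 (1.5 equiv), CH2Cl2–THF (4:1), 0 to 20 °C
Reagents that add atoms: none
Why: Na2CO3 deprotonates the acidic C7 phenol of 4 and 1,4-elimination of toluenesulfinate unmasks methide 9, while 8 and the amine condense to the anti-(E)-enamine 10; the nucleophilic carbon of 10 adds to the exocyclic CH2 of 9, ring A re-aromatises to iminium phenolate 11, and hydrolysis by the water of condensation releases the catalyst and aldehyde 12. The closest known reaction type is the secondary-amine-catalysed enantioselective alpha-alkylation of aldehydes with o-quinone methides generated from 2-(sulfonylmethyl)phenols, a formal [4+2] annulation. The pyran ring closes by 6-exo-trig attack of the C7 oxygen on the iminium or aldehyde carbon, and the hemiacetal form shields the new alpha-centre from enamine-mediated epimerisation. C2'' is controlled by the catalyst: the CPh2OSiMe3 group of the (S)-amine blocks the Re face of the enamine carbon, so the methide bonds to its Si face, which corresponds to R, whereas the anomeric centre is left uncontrolled because it becomes sp2 later. The step needs chemoselectivity for the methide terminus over the chromone C2 position and over methide self-condensation; the hindered amine is a poor nucleophile for the pyranone, the 5-OH stays hydrogen-bonded to C4=O, the departing sulfinate does not compete with the amine catalyst, and slow heterogeneous generation keeps 9 dilute beside excess 8.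

Step 6
Reactants: 13 (9R)-5,8-dihydroxy-9-(3-methylbut-3-en-1-yl)-9,10-dihydro-4H,8H-pyrano[2,3-f]chromen-4-one
Product: 14 5,7-dihydroxy-8-[(2R)-2-(1-hydroxyethyl)-5-methylhex-5-en-1-yl]-4H-chromen-4-one (both carbinol epimers)
Conditions: MeTi(OiPr)3 (4 equiv, 1 M in THF), THF, −20 to 20 °C; then H2O
Reagents that add atoms: methyltitanium triisopropoxide, C[Ti](OC(C)C)(OC(C)C)OC(C)C
Why: Chemoselective organotitanium addition to the aldehyde tautomer of the lactol, whose titanium lactolate should open readily because the chromone phenoxide is a good leaving group; the weakly basic reagent leaves the chromone and C2'' alone, and the new carbinol centre is formed without control and erased in step 8.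

Step 7
Reactants: 14 5,7-dihydroxy-8-[(2R)-2-(1-hydroxyethyl)-5-methylhex-5-en-1-yl]-4H-chromen-4-one
Product: 15 5-hydroxy-8-[(2R)-2-(1-hydroxyethyl)-5-methylhex-5-en-1-yl]-7-(methoxymethoxy)-4H-chromen-4-one
Conditions: MOMCl (1.1 equiv), K2CO3 (1.5 equiv), acetone, 0 to 20 °C
Reagents that add atoms: chloromethyl methyl ether, COCCl
Why: Chemoselective phenol O-alkylation, since only the vinylogous-acid 7-OH is deprotonated by K2CO3 while the chelated 5-OH and the secondary alcohol stay free, and capping O7 prevents hemiketal formation after the next step.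

Step 8
Reactants: 15 5-hydroxy-8-[(2R)-2-(1-hydroxyethyl)-5-methylhex-5-en-1-yl]-7-(methoxymethoxy)-4H-chromen-4-one
Product: 16 8-[(2R)-2-acetyl-5-methylhex-5-en-1-yl]-5-hydroxy-7-(methoxymethoxy)-4H-chromen-4-one
Conditions: DMP (1.3 equiv), CH2Cl2, 0 to 20 °C
Reagents that add atoms: none
Why: Dess–Martin oxidation converts both carbinol epimers into one methyl ketone under non-basic conditions that should not enolise the adjacent C2'' centre or oxidise the chelated phenol.

Step 9
Reactants: 16 8-[(2R)-2-acetyl-5-methylhex-5-en-1-yl]-5-hydroxy-7-(methoxymethoxy)-4H-chromen-4-one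
Product: 17 5-hydroxy-7-(methoxymethoxy)-8-[(2R)-5-methyl-2-(prop-1-en-2-yl)hex-5-en-1-yl]-4H-chromen-4-one
Conditions: Zn, CH2Br2, TiCl4 (reagent aged in THF, −40 to 5 °C; excess), CH2Cl2, 0 to 20 °C; then H2O
Reagents that add atoms: dibromomethane, BrCBr
Why: Takai–Lombardo methylenation with a non-basic gem-dimetallic reagent, which is the standard choice for ketones with an epimerisable alpha-centre, should convert the methyl ketone into the isopropenyl group without touching the vinylogous-ester C4 carbonyl, the MOM ether or C2'', the free 5-OH merely consuming reagent.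

Step 10
Reactants: 17 5-hydroxy-7-(methoxymethoxy)-8-[(2R)-5-methyl-2-(prop-1-en-2-yl)hex-5-en-1-yl]-4H-chromen-4-one
Product: 18 5,7-bis(methoxymethoxy)-8-[(2R)-5-methyl-2-(prop-1-en-2-yl)hex-5-en-1-yl]-4H-chromen-4-one
Conditions: NaH (1.5 equiv), MOMCl (1.5 equiv), DMF, 0 °C
Reagents that add atoms: chloromethyl methyl ether, COCCl
Why: O-alkylation of the chelated phenol after irreversible deprotonation is routine and is safe here because C2'' is no longer alpha to a carbonyl; it removes the chelating, catalyst-binding 5-OH before the arylation.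

Step 11
Reactants: 19 4-bromobenzene-1,3-diol
Product: 20 1-bromo-2,4-bis(methoxymethoxy)benzene
Conditions: NaH (2.4 equiv), MOMCl (2.4 equiv), DMF, 0 to 20 °C
Reagents that add atoms: chloromethyl methyl ether, COCCl
Why: Double Williamson-type O-alkylation of a simple resorcinol gives the bis-MOM ether needed to carry ring B through organolithium and rhodium chemistry.

Step 12
Reactants: 20 1-bromo-2,4-bis(methoxymethoxy)benzene
Product: 23 [2,4-bis(methoxymethoxy)phenyl]boronic acid, via aryllithium 21 (not isolated), via lithium borate 22 (not isolated)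
Conditions: n-BuLi, THF, −78 °C; B(OiPr)3, −78 to 20 °C; sat. aq NH4Cl
Reagents that add atoms: triisopropyl borate, CC(C)OB(OC(C)C)OC(C)C; water, O
Why: Bromine–lithium exchange, assisted by the ortho MOM oxygen, followed by borate trapping and mild hydrolysis is the standard route to arylboronic acids and the near-neutral work-up keeps the MOM ethers.

Step 13
Reactants: 18 5,7-bis(methoxymethoxy)-8-[(2R)-5-methyl-2-(prop-1-en-2-yl)hex-5-en-1-yl]-4H-chromen-4-one; 23 [2,4-bis(methoxymethoxy)phenyl]boronic acid
Product: 24 (2S)-2-[2,4-bis(methoxymethoxy)phenyl]-5,7-bis(methoxymethoxy)-8-[(2R)-5-methyl-2-(prop-1-en-2-yl)hex-5-en-1-yl]-2,3-dihydro-4H-chromen-4-one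
Conditions: [Rh(OH)(cod)]2 (3 mol %), (S)-MeO-F12-BIPHEP [(S)-2,2'-bis[bis(3,4,5-trifluorophenyl)phosphino]-6,6'-dimethoxy-1,1'-biphenyl] (7 mol %), 23 (3 equiv), toluene–H2O (10:1), 40 °C
Reagents that add atoms: none
Why: Rhodium-catalysed asymmetric 1,4-addition of an arylboronic acid to a chromone (Hayashi–Miyaura type), in which transmetalation, enantio-determining insertion of the C2=C3 bond and protonolysis should deliver the aryl group to the Re face of C2 under control of the electron-poor (S)-bisphosphine, setting 2S independently of the remote C2'' centre while the MOM ethers and both 1,1-disubstituted alkenes stay inert.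

Step 14
Reactants: 24 (2S)-2-[2,4-bis(methoxymethoxy)phenyl]-5,7-bis(methoxymethoxy)-8-[(2R)-5-methyl-2-(prop-1-en-2-yl)hex-5-en-1-yl]-2,3-dihydro-4H-chromen-4-one
Product: 25 remangiflavanone B, (2S)-2-(2,4-dihydroxyphenyl)-5,7-dihydroxy-8-[(2R)-5-methyl-2-(prop-1-en-2-yl)hex-5-en-1-yl]-2,3-dihydro-4H-chromen-4-one
Conditions: 3 M aq HCl–MeOH (1:5), 35 °C
Reagents that add atoms: none
Why: Acid-catalysed acetal solvolysis (transacetalisation to the methanol-derived formal) should free all four phenols at an acidity too low to protonate the terminal alkenes appreciably or to open the flavanone ring, so that C2 and C2'' are retained.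

Compound list
1 | 5,7-dihydroxychromone (5,7-dihydroxy-4H-chromen-4-one) | O=C1C=COc2cc(O)cc(O)c12 | starting material
2 | 8-[(dimethylamino)methyl]-5,7-dihydroxy-4H-chromen-4-one | CN(C)Cc1c(O)cc(O)c2c1OC=CC2=O | intermediate
3 | sodium p-toluenesulfinate | Cc1ccc(cc1)S(=O)[O-].[Na+] | starting material
4 | 5,7-dihydroxy-8-[(4-methylphenyl)sulfonylmethyl]-4H-chromen-4-one | Cc1ccc(cc1)S(=O)(=O)Cc1c(O)cc(O)c2c1OC=CC2=O | intermediate
5 | 4-bromo-2-methylbut-1-ene | C=C(C)CCBr | starting material
6 | (3-methylbut-3-en-1-yl)magnesium bromide (formed in situ) | C=C(C)CC[Mg]Br | intermediate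
7 | 5-methylhex-5-en-1-ol | C=C(C)CCCCO | intermediate
8 | 5-methylhex-5-enal | C=C(C)CCCC=O | intermediate
9 | 5-hydroxy-8-methylidene-4H-chromene-4,7(8H)-dione (o-quinone methide, formed in situ) | C=C1C(=O)C=C(O)C2=C1OC=CC2=O | intermediate
10 | (2S)-2-[diphenyl(trimethylsilyloxy)methyl]-1-[(1E)-5-methylhexa-1,5-dien-1-yl]pyrrolidine (enamine, formed in situ) | C=C(C)CC/C=C/N1CCC[C@H]1C(c1ccccc1)(c1ccccc1)O[Si](C)(C)C | intermediate
11 | iminium phenolate from Michael addition of 10 to 9, (R) at C2'' (formed in situ) | C=C(C)CC[C@@H](C=[N+]1CCC[C@H]1C(c1ccccc1)(c1ccccc1)O[Si](C)(C)C)Cc1c([O-])cc(O)c2c1OC=CC2=O | intermediate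
12 | (2R)-2-[(5,7-dihydroxy-4-oxo-4H-chromen-8-yl)methyl]-5-methylhex-5-enal (formed in situ) | C=C(C)CC[C@@H](C=O)Cc1c(O)cc(O)c2c1OC=CC2=O | intermediate
13 | (9R)-5,8-dihydroxy-9-(3-methylbut-3-en-1-yl)-9,10-dihydro-4H,8H-pyrano[2,3-f]chromen-4-one (lactol, both C8 anomers) | C=C(C)CC[C@@H]1Cc2c(OC1O)cc(O)c1c2OC=CC1=O | intermediate
14 | 5,7-dihydroxy-8-[(2R)-2-(1-hydroxyethyl)-5-methylhex-5-en-1-yl]-4H-chromen-4-one (both carbinol epimers) | C=C(C)CC[C@@H](C(C)O)Cc1c(O)cc(O)c2c1OC=CC2=O | intermediate
15 | 5-hydroxy-8-[(2R)-2-(1-hydroxyethyl)-5-methylhex-5-en-1-yl]-7-(methoxymethoxy)-4H-chromen-4-one (both carbinol epimers) | C=C(C)CC[C@@H](C(C)O)Cc1c(OCOC)cc(O)c2c1OC=CC2=O | intermediate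
16 | 8-[(2R)-2-acetyl-5-methylhex-5-en-1-yl]-5-hydroxy-7-(methoxymethoxy)-4H-chromen-4-one | C=C(C)CC[C@@H](C(C)=O)Cc1c(OCOC)cc(O)c2c1OC=CC2=O | intermediate
17 | 5-hydroxy-7-(methoxymethoxy)-8-[(2R)-5-methyl-2-(prop-1-en-2-yl)hex-5-en-1-yl]-4H-chromen-4-one | C=C(C)CC[C@@H](C(C)=C)Cc1c(OCOC)cc(O)c2c1OC=CC2=O | intermediate
18 | 5,7-bis(methoxymethoxy)-8-[(2R)-5-methyl-2-(prop-1-en-2-yl)hex-5-en-1-yl]-4H-chromen-4-one | C=C(C)CC[C@@H](C(C)=C)Cc1c(OCOC)cc(OCOC)c2c1OC=CC2=O | intermediate
19 | 4-bromobenzene-1,3-diol | Oc1ccc(Br)c(O)c1 | starting material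
20 | 1-bromo-2,4-bis(methoxymethoxy)benzene | COCOc1ccc(Br)c(OCOC)c1 | intermediate
21 | [2,4-bis(methoxymethoxy)phenyl]lithium (formed in situ) | [Li]c1ccc(OCOC)cc1OCOC | intermediate
22 | lithium [2,4-bis(methoxymethoxy)phenyl]tri(propan-2-yloxy)borate (formed in situ) | [Li+].CC(C)O[B-](OC(C)C)(OC(C)C)c1ccc(OCOC)cc1OCOC | intermediate
23 | [2,4-bis(methoxymethoxy)phenyl]boronic acid | COCOc1ccc(B(O)O)c(OCOC)c1 | intermediate
24 | (2S)-2-[2,4-bis(methoxymethoxy)phenyl]-5,7-bis(methoxymethoxy)-8-[(2R)-5-methyl-2-(prop-1-en-2-yl)hex-5-en-1-yl]-2,3-dihydro-4H-chromen-4-one | C=C(C)CC[C@@H](C(C)=C)Cc1c(OCOC)cc(OCOC)c2c1O[C@H](c1ccc(OCOC)cc1OCOC)CC2=O | intermediate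
25 | remangiflavanone B, (2S)-2-(2,4-dihydroxyphenyl)-5,7-dihydroxy-8-[(2R)-5-methyl-2-(prop-1-en-2-yl)hex-5-en-1-yl]-2,3-dihydro-4H-chromen-4-one | C=C(C)CC[C@H](Cc1c(O)cc(O)c2c1O[C@H](c1ccc(O)cc1O)CC2=O)C(=C)C | target

Total step count: 14. Longest linear sequence: 10 steps (steps 1, 2, 5, 6, 7, 8, 9, 10, 13, 14).

Steps most likely to fail

Step 5. The amine may be consumed by N-alkylation with the methide, or held as a stable N,O-aminal so that turnover stops, while the unsubstituted methide oligomerises; facial control may also be eroded. The fallback moves stereocontrol from a catalyst to a stoichiometric, recoverable auxiliary. It sets out from 8, which is condensed with (S)-2-(methoxymethyl)pyrrolidine over K2CO3 in Et2O at 0 °C to give the preformed enamine (2S)-2-(methoxymethyl)-1-[(1E)-5-methylhexa-1,5-dien-1-yl]pyrrolidine F1. An excess of this enamine is combined with 4 and Na2CO3 in THF, so that methide 9 is intercepted in an inverse-electron-demand hetero-Diels–Alder reaction. The methoxymethyl group is expected to shield the same enamine face as in the catalytic version. The product is the isolable aminal (9R)-5-hydroxy-8-[(2S)-2-(methoxymethyl)pyrrolidin-1-yl]-9-(3-methylbut-3-en-1-yl)-9,10-dihydro-4H,8H-pyrano[2,3-f]chromen-4-one F2. Hydrolysis with AcOH–H2O–THF at 20 °C rejoins the route at 13. Any shortfall in enantiomeric purity at C2'' becomes a diastereomer after step 13 and can be removed there.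

Step 13. Insertion of the hindered, electron-rich 2-alkoxyaryl group may be slower than protodeboronation, and the ligand may discriminate poorly between the faces of this 5,8-disubstituted chromone. The fallback gives up catalyst control at C2 and relies on separation, which is possible because C2'' is already fixed. It sets out from 18 and 23: Pd(OCOCF3)2 with 2,2'-bipyridine and NH4PF6 in wet 1,2-dichloroethane at 60 °C (cationic divalent palladium) adds the aryl group without facial bias. This should give 24 together with its C2 epimer, (2R)-2-[2,4-bis(methoxymethoxy)phenyl]-5,7-bis(methoxymethoxy)-8-[(2R)-5-methyl-2-(prop-1-en-2-yl)hex-5-en-1-yl]-2,3-dihydro-4H-chromen-4-one F3. The diastereomers are separated by preparative HPLC. The unwanted epimer is re-equilibrated at C2 with NaOAc in warm EtOH, by reversible opening of the pyranone ring that cannot touch C2'', and separated again. The route is rejoined at 24.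

Step 14. Under protic acid the C7 hydroxyl may add to the protonated isopropenyl group (chroman formation), the alkenes may add methanol, and the electron-rich benzylic C2–O1 bond may ionise with loss of configuration at C2. The fallback replaces acetal solvolysis by aprotic silyl transfer. It sets out from 24: TMSOTf with 2,2'-bipyridyl in MeCN at 0 °C exchanges each aryl MOM ether for a trimethylsilyl ether under buffered, non-protic conditions. This gives (2S)-8-[(2R)-5-methyl-2-(prop-1-en-2-yl)hex-5-en-1-yl]-2-[2,4-bis(trimethylsilyloxy)phenyl]-5,7-bis(trimethylsilyloxy)-2,3-dihydro-4H-chromen-4-one F4. Stirring in water–THF at 20 °C and near-neutral pH removes the silyl groups and arrives at 25.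

Further compounds
F1 | step 5 | (2S)-2-(methoxymethyl)-1-[(1E)-5-methylhexa-1,5-dien-1-yl]pyrrolidine | C=C(C)CC/C=C/N1CCC[C@H]1COC
F2 | step 5 | (9R)-5-hydroxy-8-[(2S)-2-(methoxymethyl)pyrrolidin-1-yl]-9-(3-methylbut-3-en-1-yl)-9,10-dihydro-4H,8H-pyrano[2,3-f]chromen-4-one | C=C(C)CC[C@@H]1Cc2c(OC1N1CCC[C@H]1COC)cc(O)c1c2OC=CC1=O
F3 | step 13 | (2R)-2-[2,4-bis(methoxymethoxy)phenyl]-5,7-bis(methoxymethoxy)-8-[(2R)-5-methyl-2-(prop-1-en-2-yl)hex-5-en-1-yl]-2,3-dihydro-4H-chromen-4-one | C=C(C)CC[C@@H](C(C)=C)Cc1c(OCOC)cc(OCOC)c2c1O[C@@H](c1ccc(OCOC)cc1OCOC)CC2=O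
F4 | step 14 | (2S)-8-[(2R)-5-methyl-2-(prop-1-en-2-yl)hex-5-en-1-yl]-2-[2,4-bis(trimethylsilyloxy)phenyl]-5,7-bis(trimethylsilyloxy)-2,3-dihydro-4H-chromen-4-one | C=C(C)CC[C@@H](C(C)=C)Cc1c(O[Si](C)(C)C)cc(O[Si](C)(C)C)c2c1O[C@H](c1ccc(O[Si](C)(C)C)cc1O[Si](C)(C)C)CC2=O
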